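**Retrosynthetic overview**

1. Germacranolide numbering is used: lactone O1–C6, C7, C11(=C13H2), C12(=O); ester on C8; C9; C10(–C14HO)=C1; C2; C3; C4(–C15H2OH)=C5–C6. The endgame is an invertive esterification of C8–OH, then one acidic step that frees C14 (dioxolane to CHO) and C15 (silyl ether to OH).
2. Key disconnection C7–C8 of the ten-membered ring: the C8 carbinol is homoallylic to the exocyclic C11=C13 methylene through C7, and the allyl triad C13–C11–C7 lies inside the five-membered lactone ring (O1, C12, C11, C7, C6). The lactone is therefore carried as a flat 3-(bromomethyl)butenolide (C13–Br, C7=C11) whose γ-carbon C7 adds to a tethered C8 aldehyde (Cr(II), Nozaki–Hiyama); this closes the carbocycle, creates C7 and C8 and moves the olefin to the exo position in one operation.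
3. The cyclisation substrate (one stereocentre, C6) comes from an open-chain bis-allylic alcohol by acylation with 2-(bromomethyl)acrylic acid and ring-closing metathesis (butenolide, first ring).
4. The chain is joined at C3–C4 by B-alkyl Suzuki coupling of a (Z)-vinyl iodide (C4–C7, C15; asymmetric alkynylation of crotonaldehyde, then trans-hydroalumination/iodination) with the 9-BBN adduct of a diene acetal (C1–C3, C8–C10, C14; formyl-ylide Wittig reaction with acrolein).
5. Ring order: butenolide (step 9), then the ten-membered carbocycle as the last ring (step 12).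

Key step: step 12

Remark: (R,R)-ProPhenol is assumed to be the ligand antipode that delivers the (S)-carbinol 3 (if its facial sense is the opposite, the (S,S)-ligand is used); the CIP descriptor at C6 changes along the route (S in 3–17, R from 18 on) only because substituent priorities change.

**Route**

Step 1
Reactants: 1 tert-butyl(diphenyl)(prop-2-yn-1-yloxy)silane; 2 (E)-but-2-enal
Product: 3 (4S,5E)-1-[(tert-butyldiphenylsilyl)oxy]hept-5-en-2-yn-4-ol
Conditions: Me2Zn (3 equiv), (R,R)-ProPhenol (20 mol%), Ph3P=O (40 mol%), toluene, 0 °C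
Reagents that add atoms: none
Why: Zn–ProPhenol-catalysed enantioselective alkynylation (alkynylzinc 1,2-addition to an enal): the dinuclear zinc catalyst binds aldehyde and alkynylzinc together and should deliver the alkyne to one enantioface of the carbonyl, setting the C6 carbinol (S here), with 1,2- rather than 1,4-addition as is usual for alkynylzinc reagents.

Step 2
Reactants: 3 (4S,5E)-1-[(tert-butyldiphenylsilyl)oxy]hept-5-en-2-yn-4-ol
Product: 5 (2Z,4S,5E)-1-[(tert-butyldiphenylsilyl)oxy]-2-iodohepta-2,5-dien-4-ol, via cyclic alkenylalanate 4 (not isolated)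
Conditions: Red-Al, THF, 0 °C → rt; then I2, −78 → 0 °C
Reagents that add atoms: iodine, II
Why: Hydroxyl-directed trans-hydroalumination of the propargylic alcohol (Red-Al) should place H on C5 and Al on C4 through cyclic alanate 4, and iodinolysis with retention then gives the (Z)-vinyl iodide that fixes the ring-cis C4=C5 geometry, while the isolated propenyl group, the silyl ether and the C6 stereocentre are untouched.

Step 3
Reactants: 6 (3-bromopropoxy)(tert-butyl)dimethylsilane
Product: 7 {3-[(tert-butyldimethylsilyl)oxy]propyl}triphenylphosphonium bromide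
Conditions: PPh3, MeCN, reflux
Reagents that add atoms: triphenylphosphine, c1ccc(cc1)P(c1ccccc1)c1ccccc1
Why: SN2 quaternisation of triphenylphosphine by the primary bromide (phosphonium salt formation); no stereocentre is involved.

Step 4
Reactants: 7 {3-[(tert-butyldimethylsilyl)oxy]propyl}triphenylphosphonium bromide; 8 ethyl formate
Product: 10 4-[(tert-butyldimethylsilyl)oxy]-2-(triphenyl-λ5-phosphanylidene)butanal, via unformylated ylide 9 (not isolated)
Conditions: KOtBu (2.1 equiv), THF, 0 °C; then HCO2Et, 0 °C → rt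
Reagents that add atoms: none
Why: Deprotonation to ylide 9 and C-acylation with ethyl formate (ylide formylation), the excess base removing the acidic proton of the formylphosphonium ion, should give the stabilised α-formyl ylide that carries C8–C10 and C14.

Step 5
Reactants: 10 4-[(tert-butyldimethylsilyl)oxy]-2-(triphenyl-λ5-phosphanylidene)butanal; 11 prop-2-enal (acrolein)
Product: 12 (2E)-2-{2-[(tert-butyldimethylsilyl)oxy]ethyl}penta-2,4-dienal
Conditions: acrolein (3 equiv), BHT (cat.), toluene, 60 °C
Reagents that add atoms: none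
Why: Wittig olefination with a stabilised α-branched formyl ylide should react only at the aldehyde of acrolein and give the E enal under thermodynamic control, i.e. formyl trans and the CH2CH2O arm cis to the vinyl group, which is the ring-cis C1=C10 geometry of the target.

Step 6
Reactants: 12 (2E)-2-{2-[(tert-butyldimethylsilyl)oxy]ethyl}penta-2,4-dienal
Product: 13 2-[(3E)-1-{[tert-butyl(dimethyl)silyl]oxy}hexa-3,5-dien-3-yl]-1,3-dioxolane
Conditions: TMSOCH2CH2OTMS, TMSOTf (5 mol%), CH2Cl2, −78 °C; pyridine quench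
Reagents that add atoms: 1,2-bis(trimethylsilyloxy)ethane, C[Si](C)(C)OCCO[Si](C)(C)C
Why: Noyori acetalisation (TMSOTf-catalysed transfer of the glycol from its bis-silyl ether at −78 °C) should mask the enal as its dioxolane without double-bond migration or loss of the TBS ether, so that C14 keeps the aldehyde oxidation level but stays inert until the last step.

Step 7
Reactants: 13 2-[(3E)-1-{[tert-butyl(dimethyl)silyl]oxy}hexa-3,5-dien-3-yl]-1,3-dioxolane; 5 (2Z,4S,5E)-1-[(tert-butyldiphenylsilyl)oxy]-2-iodohepta-2,5-dien-4-ol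
Product: 15 (2E,4S,5E,9E)-12-[(tert-butyldimethylsilyl)oxy]-6-{[(tert-butyldiphenylsilyl)oxy]methyl}-10-(1,3-dioxolan-2-yl)dodeca-2,5,9-trien-4-ol, via B-alkyl-9-BBN adduct 14 (not isolated)
Conditions: 9-BBN, THF, 0 °C → rt; then 5, PdCl2(dppf) (5 mol%), AsPh3, Cs2CO3, DMF/H2O, rt
Reagents that add atoms: none
Why: 9-BBN should add to the terminal vinyl carbon of the diene only (the trisubstituted alkene is too hindered), and the resulting primary alkylborane undergoes B-alkyl Suzuki–Miyaura coupling with the vinyl iodide with retention of both olefin geometries in the presence of the free alcohol, joining C3 to C4.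

Step 8
Reactants: 15 (2E,4S,5E,9E)-12-[(tert-butyldimethylsilyl)oxy]-6-{[(tert-butyldiphenylsilyl)oxy]methyl}-10-(1,3-dioxolan-2-yl)dodeca-2,5,9-trien-4-ol; 16 2-(bromomethyl)prop-2-enoic acid
Product: 17 (2E,4S,5E,9E)-12-[(tert-butyldimethylsilyl)oxy]-6-{[(tert-butyldiphenylsilyl)oxy]methyl}-10-(1,3-dioxolan-2-yl)dodeca-2,5,9-trien-4-yl 2-(bromomethyl)prop-2-enoate
Conditions: DCC, DMAP (5 mol%), CH2Cl2, −20 → 0 °C
Reagents that add atoms: none
Why: Steglich esterification (carbodiimide activation, acyl transfer by DMAP) acylates the only free hydroxyl with retention at C6; low temperature and a catalytic amount of DMAP limit its addition to the bromomethacrylate.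

Step 9
Reactants: 17 (2E,4S,5E,9E)-12-[(tert-butyldimethylsilyl)oxy]-6-{[(tert-butyldiphenylsilyl)oxy]methyl}-10-(1,3-dioxolan-2-yl)dodeca-2,5,9-trien-4-yl 2-(bromomethyl)prop-2-enoate
Product: 18 (5R)-3-(bromomethyl)-5-[(1E,5E)-8-[(tert-butyldimethylsilyl)oxy]-2-{[(tert-butyldiphenylsilyl)oxy]methyl}-6-(1,3-dioxolan-2-yl)octa-1,5-dien-1-yl]furan-2(5H)-one
Conditions: second-generation Ru benzylidene metathesis catalyst (5–10 mol%), CH2Cl2 (5 mM), 40 °C
Reagents that add atoms: none
Why: Ring-closing metathesis between the propenyl group and the acrylate (propene is lost) should close the five-membered lactone as the 3-(bromomethyl)butenolide, the two trisubstituted chain olefins being too hindered to enter the cycle and C6 being untouched.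

Step 10
Reactants: 18 (5R)-3-(bromomethyl)-5-[(1E,5E)-8-[(tert-butyldimethylsilyl)oxy]-2-{[(tert-butyldiphenylsilyl)oxy]methyl}-6-(1,3-dioxolan-2-yl)octa-1,5-dien-1-yl]furan-2(5H)-one
Product: 19 (5R)-3-(bromomethyl)-5-[(1E,5E)-2-{[(tert-butyldiphenylsilyl)oxy]methyl}-6-(1,3-dioxolan-2-yl)-8-hydroxyocta-1,5-dien-1-yl]furan-2(5H)-one
Conditions: HF·pyridine, THF, 0 °C
Reagents that add atoms: none
Why: Fluoride-mediated desilylation: the primary alkyl TBS ether is cleaved much faster than the bulkier primary TBDPS ether, and unbuffered, anhydrous HF·pyridine offers no free amine or base to attack the allylic bromide, the acidic C6–H or the dioxolane.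

Step 11
Reactants: 19 (5R)-3-(bromomethyl)-5-[(1E,5E)-2-{[(tert-butyldiphenylsilyl)oxy]methyl}-6-(1,3-dioxolan-2-yl)-8-hydroxyocta-1,5-dien-1-yl]furan-2(5H)-one
Product: 20 (5R)-3-(bromomethyl)-5-[(1E,5E)-2-{[(tert-butyldiphenylsilyl)oxy]methyl}-6-(1,3-dioxolan-2-yl)-8-oxoocta-1,5-dien-1-yl]furan-2(5H)-one
Conditions: Dess–Martin periodinane, NaHCO3, CH2Cl2, 0 °C; used at once
Reagents that add atoms: none
Why: Dess–Martin oxidation under bicarbonate buffer converts the primary alcohol into the β,γ-unsaturated aldehyde without base- or acid-induced migration of the C1=C10 bond; the aldehyde is used without purification.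

Step 12
Reactants: 20 (5R)-3-(bromomethyl)-5-[(1E,5E)-2-{[(tert-butyldiphenylsilyl)oxy]methyl}-6-(1,3-dioxolan-2-yl)-8-oxoocta-1,5-dien-1-yl]furan-2(5H)-one
Product: 22 (3aR,4S,6E,10E,11aR)-10-{[(tert-butyldiphenylsilyl)oxy]methyl}-6-(1,3-dioxolan-2-yl)-4-hydroxy-3-methylidene-3a,4,5,8,9,11a-hexahydrocyclodeca[b]furan-2(3H)-one, via allylchromium(III) species 21 (not isolated)
Conditions: CrCl2 (8 equiv), THF, rt, syringe-pump addition of 20 (final 2 mM); aqueous work-up
Reagents that add atoms: none
Why: Two Cr(II) centres insert into the allylic C13–Br bond to give allylchromium(III) species 21 with the metal on the primary carbon C13, and its γ-carbon C7 adds to the tethered C8 aldehyde through a six-membered Zimmerman–Traxler transition state (SE2′), so the butenolide double bond moves out of the ring to C11=C13. The closest known reaction type is the Nozaki–Hiyama (Barbier) allylation of aldehydes by 2-(bromomethyl)acrylate-type bromides, including 3-(bromomethyl)butenolides, and its intramolecular use to close ten-membered germacranolide rings. The ten-membered ring closes by the C7–C8 bond in a 10-exo-trig attack on the carbonyl, the two cis trisubstituted olefins already bending the C5–C9 tether back towards C7. C7 is controlled by C6: in a chair transition state C9 must be gauche to C6, and attack on the face syn to C5 would push C5 and C9 into a syn-pentane-type contact, so C8 should add anti to the C5 substituent and give the trans-fused lactone. C8 is controlled by the chair itself: the butenolide locks the γ-substituent C6 trans to C13 (E-crotyl-like, pseudo-equatorial), and with the C9 chain pseudo-equatorial the anti carbinol (8S) results, i.e. the C8 epimer of the target, which step 13 corrects by inversion. The step needs γ- over α-attack (secured by chromium residing on primary C13), cyclisation over oligomerisation (syringe-pump addition, 2 mM) and a single carbonyl electrophile (C14 is an acetal; lactone, silyl ethers and olefins are inert to allylchromium).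

Step 13
Reactants: 22 (3aR,4S,6E,10E,11aR)-10-{[(tert-butyldiphenylsilyl)oxy]methyl}-6-(1,3-dioxolan-2-yl)-4-hydroxy-3-methylidene-3a,4,5,8,9,11a-hexahydrocyclodeca[b]furan-2(3H)-one; 23 (2R)-2-methylbutanoic acid
Product: 24 (3aR,4R,6E,10E,11aR)-10-{[(tert-butyldiphenylsilyl)oxy]methyl}-6-(1,3-dioxolan-2-yl)-3-methylidene-2-oxo-2,3,3a,4,5,8,9,11a-octahydrocyclodeca[b]furan-4-yl (2R)-2-methylbutanoate
Conditions: PPh3, DIAD, toluene, 0 °C → rt
Reagents that add atoms: none
Why: Mitsunobu esterification: the alkoxyphosphonium ion of the C8 alcohol is displaced by the carboxylate in an SN2 step, so the ester is installed with inversion to the 8R configuration of the target, while the acid's own α-stereocentre is not touched because the carboxylate acts only as an O-nucleophile.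

Step 14
Reactants: 24 (3aR,4R,6E,10E,11aR)-10-{[(tert-butyldiphenylsilyl)oxy]methyl}-6-(1,3-dioxolan-2-yl)-3-methylidene-2-oxo-2,3,3a,4,5,8,9,11a-octahydrocyclodeca[b]furan-4-yl (2R)-2-methylbutanoate
Product: 25 (3aR,4R,6E,10E,11aR)-6-formyl-10-(hydroxymethyl)-3-methylidene-2-oxo-2,3,3a,4,5,8,9,11a-octahydrocyclodeca[b]furan-4-yl (2R)-2-methylbutanoate (CNP0168859.5)
Conditions: 48% aq. HF, MeCN, 0 °C → rt
Reagents that add atoms: water, O
Why: Aqueous HF cleaves the Si–O bond of the TBDPS ether and hydrolyses the dioxolane, which ionises easily to a conjugated oxocarbenium ion, giving the allylic alcohol and the E enal (the stable geometry) without touching the ester, the α-methylene lactone or any stereocentre.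

**Compound list**

1 | tert-butyl(diphenyl)(prop-2-yn-1-yloxy)silane | C#CCO[Si](c1ccccc1)(c1ccccc1)C(C)(C)C | starting material
2 | (E)-but-2-enal | C/C=C/C=O | starting material
3 | (4S,5E)-1-[(tert-butyldiphenylsilyl)oxy]hept-5-en-2-yn-4-ol | O[C@@H](/C=C/C)C#CCO[Si](c1ccccc1)(c1ccccc1)C(C)(C)C | intermediate
4 | cyclic alkenylalanate (sodium 1,2-oxaluminol-2-uide carrying two 2-methoxyethoxy groups on Al) | COCCO[Al-]1(OCCOC)O[C@@H](/C=C/C)C=C1CO[Si](c2ccccc2)(c2ccccc2)C(C)(C)C.[Na+] | intermediate (not isolated)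
5 | (2Z,4S,5E)-1-[(tert-butyldiphenylsilyl)oxy]-2-iodohepta-2,5-dien-4-ol | O[C@@H](/C=C/C)/C=C(/CO[Si](c1ccccc1)(c1ccccc1)C(C)(C)C)I | intermediate
6 | (3-bromopropoxy)(tert-butyl)dimethylsilane | BrCCCO[Si](C)(C)C(C)(C)C | starting material
7 | {3-[(tert-butyldimethylsilyl)oxy]propyl}triphenylphosphonium bromide | CC(C)(C)[Si](C)(C)OCCC[P+](c1ccccc1)(c1ccccc1)c1ccccc1.[Br-] | intermediate
8 | ethyl formate | CCOC=O | starting material
9 | {3-[(tert-butyldimethylsilyl)oxy]propylidene}triphenylphosphorane | CC(C)(C)[Si](C)(C)OCCC=P(c1ccccc1)(c1ccccc1)c1ccccc1 | intermediate (not isolated)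
10 | 4-[(tert-butyldimethylsilyl)oxy]-2-(triphenyl-λ5-phosphanylidene)butanal | CC(C)(C)[Si](C)(C)OCCC(C=O)=P(c1ccccc1)(c1ccccc1)c1ccccc1 | intermediate
11 | prop-2-enal (acrolein) | C=CC=O | starting material
12 | (2E)-2-{2-[(tert-butyldimethylsilyl)oxy]ethyl}penta-2,4-dienal | C=C/C=C(/C=O)CCO[Si](C)(C)C(C)(C)C | intermediate
13 | 2-[(3E)-1-{[tert-butyl(dimethyl)silyl]oxy}hexa-3,5-dien-3-yl]-1,3-dioxolane | C=C/C=C(/C1OCCO1)CCO[Si](C)(C)C(C)(C)C | intermediate
14 | 9-[(3E)-6-[(tert-butyldimethylsilyl)oxy]-4-(1,3-dioxolan-2-yl)hex-3-en-1-yl]-9-borabicyclo[3.3.1]nonane | B1(CC/C=C(/C3OCCO3)CCO[Si](C)(C)C(C)(C)C)C2CCCC1CCC2 | intermediate (not isolated)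
15 | (2E,4S,5E,9E)-12-[(tert-butyldimethylsilyl)oxy]-6-{[(tert-butyldiphenylsilyl)oxy]methyl}-10-(1,3-dioxolan-2-yl)dodeca-2,5,9-trien-4-ol | O[C@@H](/C=C/C)/C=C(/CO[Si](c1ccccc1)(c1ccccc1)C(C)(C)C)CC/C=C(/C1OCCO1)CCO[Si](C)(C)C(C)(C)C | intermediate
16 | 2-(bromomethyl)prop-2-enoic acid | C=C(CBr)C(=O)O | starting material
17 | 2-(bromomethyl)prop-2-enoate ester of 15 | C=C(CBr)C(=O)O[C@@H](/C=C/C)/C=C(/CO[Si](c1ccccc1)(c1ccccc1)C(C)(C)C)CC/C=C(/C1OCCO1)CCO[Si](C)(C)C(C)(C)C | intermediate
18 | (5R)-3-(bromomethyl)-5-[(1E,5E)-8-[(tert-butyldimethylsilyl)oxy]-2-{[(tert-butyldiphenylsilyl)oxy]methyl}-6-(1,3-dioxolan-2-yl)octa-1,5-dien-1-yl]furan-2(5H)-one | O=C1O[C@@H](C=C1CBr)/C=C(/CO[Si](c2ccccc2)(c2ccccc2)C(C)(C)C)CC/C=C(/C2OCCO2)CCO[Si](C)(C)C(C)(C)C | intermediate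
19 | (5R)-3-(bromomethyl)-5-[(1E,5E)-2-{[(tert-butyldiphenylsilyl)oxy]methyl}-6-(1,3-dioxolan-2-yl)-8-hydroxyocta-1,5-dien-1-yl]furan-2(5H)-one | O=C1O[C@@H](C=C1CBr)/C=C(/CO[Si](c2ccccc2)(c2ccccc2)C(C)(C)C)CC/C=C(/C2OCCO2)CCO | intermediate
20 | (5R)-3-(bromomethyl)-5-[(1E,5E)-2-{[(tert-butyldiphenylsilyl)oxy]methyl}-6-(1,3-dioxolan-2-yl)-8-oxoocta-1,5-dien-1-yl]furan-2(5H)-one | O=C1O[C@@H](C=C1CBr)/C=C(/CO[Si](c2ccccc2)(c2ccccc2)C(C)(C)C)CC/C=C(/C2OCCO2)CC=O | intermediate
21 | allylchromium(III) dichloride derived from 20 (Cr on the former CH2Br carbon) | O=C1O[C@@H](C=C1C[Cr](Cl)Cl)/C=C(/CO[Si](c2ccccc2)(c2ccccc2)C(C)(C)C)CC/C=C(/C2OCCO2)CC=O | intermediate (not isolated)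
22 | (3aR,4S,6E,10E,11aR)-10-{[(tert-butyldiphenylsilyl)oxy]methyl}-6-(1,3-dioxolan-2-yl)-4-hydroxy-3-methylidene-3a,4,5,8,9,11a-hexahydrocyclodeca[b]furan-2(3H)-one (trans-fused lactone, both ring olefins cis in the ring, C8 epimeric to the target) | C=C1C(=O)O[C@@H]2/C=C(/CO[Si](c3ccccc3)(c3ccccc3)C(C)(C)C)CC/C=C(/C3OCCO3)C[C@H](O)[C@@H]12 | intermediate
23 | (2R)-2-methylbutanoic acid | CC[C@@H](C)C(=O)O | starting material
24 | (3aR,4R,6E,10E,11aR)-10-{[(tert-butyldiphenylsilyl)oxy]methyl}-6-(1,3-dioxolan-2-yl)-3-methylidene-2-oxo-2,3,3a,4,5,8,9,11a-octahydrocyclodeca[b]furan-4-yl (2R)-2-methylbutanoate | C=C1C(=O)O[C@@H]2/C=C(/CO[Si](c3ccccc3)(c3ccccc3)C(C)(C)C)CC/C=C(/C3OCCO3)C[C@@H](OC(=O)[C@H](C)CC)[C@@H]12 | intermediate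
25 | (3aR,4R,6E,10E,11aR)-6-formyl-10-(hydroxymethyl)-3-methylidene-2-oxo-2,3,3a,4,5,8,9,11a-octahydrocyclodeca[b]furan-4-yl (2R)-2-methylbutanoate (CNP0168859.5) | C=C1C(=O)O[C@@H]2/C=C(/CO)CC/C=C(/C=O)C[C@@H](OC(=O)[C@H](C)CC)[C@@H]12 | target

**Step count and risks**

Total step count: 14. Longest linear sequence: 12 steps (6 to 25 through steps 3–7 and 8–14).

Steps most likely to fail:

1. Step 12 (ring closure). The allylchromium species may be lost before it finds the aldehyde at high dilution, by vinylogous β-elimination of the lactone carboxylate (ring opening) or by protonation. Oligomerisation may compete, and ring strain could erode or reverse the chair preference at C8. Were the sense at C8 reversed, the ester would be introduced with retention (carbodiimide acylation) instead of inversion. Fallback for loss of the organometallic, setting out from 19 and coming back at 22: bromide 19 is borylated with bis(pinacolato)diboron and Pd2(dba)3 (toluene, 50 °C) to the allylboronate alcohol F1. Dess–Martin oxidation gives the boronate aldehyde F2, which is not purified but cyclised at high dilution with catalytic Sc(OTf)3 in toluene. This is an allylboration through the same closed chair transition state, with a covalent C–B bond that cannot eliminate. Hydrolysis of the B–O bond on work-up returns 22.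

2. Step 13 (invertive esterification). Activation of the hindered C8 carbinol may be slow, so that elimination towards C9 or addition of the phosphine to the α-methylene lactone competes with SN2 displacement. Fallback, setting out from 22 and coming back at 24: 22 is converted with chloromethanesulfonyl chloride and pyridine (CH2Cl2, 0 °C) into the chloromethanesulfonate F3. This is displaced with inversion by caesium (2R)-2-methylbutanoate F4 (prepared from 23 and Cs2CO3) with 18-crown-6 in toluene at 80 °C, giving 24.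

3. Step 7 (hydroboration and coupling). Hydroboration of the conjugated diene may occur in part at the internal position or twice, and the homoallylic borane may protodeboronate during coupling. Fallback, setting out from 5 and coming back at 15: 9-BBN is added to commercial acrolein diethyl acetal to give the alkylborane F5, which is coupled with 5 under the same Suzuki conditions to the diethyl acetal F6. Mild acid hydrolysis (PPTS, acetone/water) gives the aldehyde F7. Wittig reaction with ylide 10 (toluene, 80 °C) gives the E enal F8. Acetalisation as in step 6, followed by brief K2CO3/MeOH to free the carbinol from its transient silyl ether, returns 15.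

Further compounds
F1 | step 12 | (5R)-5-[(1E,5E)-2-{[(tert-butyldiphenylsilyl)oxy]methyl}-6-(1,3-dioxolan-2-yl)-8-hydroxyocta-1,5-dien-1-yl]-3-[(4,4,5,5-tetramethyl-1,3,2-dioxaborolan-2-yl)methyl]furan-2(5H)-one | O=C1O[C@@H](C=C1CB2OC(C)(C)C(C)(C)O2)/C=C(/CO[Si](c2ccccc2)(c2ccccc2)C(C)(C)C)CC/C=C(/C2OCCO2)CCO
F2 | step 12 | (5R)-5-[(1E,5E)-2-{[(tert-butyldiphenylsilyl)oxy]methyl}-6-(1,3-dioxolan-2-yl)-8-oxoocta-1,5-dien-1-yl]-3-[(4,4,5,5-tetramethyl-1,3,2-dioxaborolan-2-yl)methyl]furan-2(5H)-one | O=C1O[C@@H](C=C1CB2OC(C)(C)C(C)(C)O2)/C=C(/CO[Si](c2ccccc2)(c2ccccc2)C(C)(C)C)CC/C=C(/C2OCCO2)CC=O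
F3 | step 13 | chloromethanesulfonate of 22 (4S) | C=C1C(=O)O[C@@H]2/C=C(/CO[Si](c3ccccc3)(c3ccccc3)C(C)(C)C)CC/C=C(/C3OCCO3)C[C@H](OS(=O)(=O)CCl)[C@@H]12
F4 | step 13 | caesium (2R)-2-methylbutanoate | CC[C@@H](C)C(=O)[O-].[Cs+]
F5 | step 7 | 9-(3,3-diethoxypropyl)-9-borabicyclo[3.3.1]nonane | CCOC(CCB1C2CCCC1CCC2)OCC
F6 | step 7 | (4E,6S,7E)-4-{[(tert-butyldiphenylsilyl)oxy]methyl}-1,1-diethoxynona-4,7-dien-6-ol | O[C@@H](/C=C/C)/C=C(/CO[Si](c1ccccc1)(c1ccccc1)C(C)(C)C)CCC(OCC)OCC
F7 | step 7 | (4E,6S,7E)-4-{[(tert-butyldiphenylsilyl)oxy]methyl}-6-hydroxynona-4,7-dienal | O[C@@H](/C=C/C)/C=C(/CO[Si](c1ccccc1)(c1ccccc1)C(C)(C)C)CCC=O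
F8 | step 7 | (2E,6E,8S,9E)-2-{2-[(tert-butyldimethylsilyl)oxy]ethyl}-6-{[(tert-butyldiphenylsilyl)oxy]methyl}-8-hydroxyundeca-2,6,9-trienal | O[C@@H](/C=C/C)/C=C(/CO[Si](c1ccccc1)(c1ccccc1)C(C)(C)C)CC/C=C(/C=O)CCO[Si](C)(C)C(C)(C)C
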